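## Structural features

The target is a trans-fused eremophilane decalin: ring A (C1–C5, C10) and ring B (C5–C10) share the C5–C10 bond, and the quaternary C5 carries an axial methyl (C14) anti to H-10. Five stereocentres lie on one unbroken chain, C3–C4–C5–C10–C9: the ester oxygen at C3 and the methyl C15 at C4 are equatorial, C15 is cis to C14, and the C9 hydroxyl is equatorial. Ring B holds the C8 ketone between the C9 carbinol and a fully substituted exocyclic alkene C7=C11 of E geometry (hydroxymethyl C12 syn to C6, methyl C13 syn to the carbonyl). The C3 oxygen is acylated by (2E,4E,6E)-5-methyldodeca-2,4,6-trienoic acid. The fragile groups are the α-ketol (ketol shift, epimerisation at C9), the γ-hydroxy enone (its Z isomer would close to a hemiketal and then a furan), the primary allylic alcohol and the trienoate, which is a base- and light-sensitive Michael acceptor. The real difficulties are the quaternary C5 with fixed configuration relative to C4 and C10, and the geometry of the tetrasubstituted alkene. The key step uses the fact that, once ring A is opened between C5 and C10, O-3 is allylic to a C4=C5 alkene while C10 is the α-carbon of the C9 carboxyl. Tying C9 to O-3 gives a six-membered lactone whose ketene acetal and alkene form the 1,5-diene C10=C9–O–C3–C4=C5.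

## Logic of the disconnections

Compound 38 is traced back to compound 37 (silicon on O-9) and then to compound 36 (C12 as aldehyde). Compound 36 is cut at the C3–O acyl bond into compounds 26 and 35. The trienoate cannot survive the enolate chemistry that builds ring B and the alkylidene, so it is attached late. The gain is a convergent union of a C15 core with a C13 acid. The demand is an esterification of a flanked secondary alcohol that leaves the triene geometry and the aldehyde alone, followed by an aldehyde reduction that spares the C8 ketone.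

Compound 35 comes from compound 34, which is cut at its C6=C7 double bond into compounds 29 and 33, and compound 29 is cut at C4=C5 into compounds 27 and 28. Both cuts are placed at alkenes that a stereoselective olefination can form, which reduces the acid to four commercial pieces (27, 28, 30 and 31, the last two giving 33 through 32). The demand is E selectivity in both olefinations.

Compound 26 is traced through compounds 25 and 23 to compounds 21 and 22 by cutting C7=C11. The three-carbon unit C11–C13 is added to the C7 methylene of the ring ketone at the aldehyde oxidation level of C12, so that the E isomer can be reached by equilibration of an ene-dicarbonyl system. The forward steps must enolise towards C7 and not C9, avoid retro-aldol cleavage, and end with C12 anti to the C8 carbonyl.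

Compound 21 comes from compound 20, which is cut at C8–C9 to compound 19. This removes ring B and both its oxygen functions in one operation and leaves two aldehydes on a ring A that already holds C3, C4, C5 and C10. The forward step must make the unhindered C8 aldehyde the acyl-anion partner and deliver the C9 oxygen equatorial.

Compound 19 is simplified through compounds 18, 17 and 16 to compound 15 by functional-group changes only. The C3–O and C4–H bonds are traced to the C3=C4 alkene, and the two aldehydes to the carboxyl and the benzyl ether. The demand is hydroboration on the face anti to C14 in a monocyclic ring.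

Compound 15 is cut at C5–C10 and reconnected at C3–O to give compound 12, by way of compounds 14 and 13. This is the strategic cut: it removes the quaternary centre and the C10 stereocentre together and replaces them by one carbinol centre and one alkene geometry. The forward step must transfer chirality completely through a boat transition state and form a bond to a fully substituted alkene terminus. A check of the descriptors shows that (6S,2Z) in compound 12 leads to (1R,2S) in compound 15, and that these centres are C10 (R) and C5 (R) of compound 38, the descriptor at C5 changing only because substituent ranks change. These structures need no correction.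

Compound 12 is opened at the lactone C–O bond to compound 10 (through compound 11), and the C3 carbinol is traced to the ketone of compound 9. The lactone is closed under neutral conditions because the C3–O bond, allylic to a fully substituted alkene, would ionise in acid. The demand is an enantioselective reduction of a ketone flanked by a branched alkenyl and a primary alkyl group.

Compound 9 is cut at the C2–C3 bond into compounds 6 and 8 (through compound 7), and compound 6 is traced through compound 5 to compounds 2 and 3 (through compound 4) by cutting C5–C6; compound 2 comes from compound 1. The alkene geometry is thereby reduced to the geometry of an enol triflate, which chelation fixes, and the stereoretentive coupling must carry it through. This is shorter than carbometallation of an ynoate with electrophilic trapping, where geometric leakage is a risk.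

## Other disconnections considered

Alternative 1: The cut goes through C4–C5 and C1–C10, so ring A is added in one cycloaddition to the C5=C10 bond of a ring B quinone, 2-methoxy-5-methylcyclohexa-2,5-diene-1,4-dione A1, by the silyloxydiene triisopropyl{[(3Z)-penta-1,3-dien-3-yl]oxy}silane A2. In the forward direction TiCl2(OiPr)2 and one enantiomer of 1,1'-bi-2-naphthol would hold A1 in a chelate between the C9 carbonyl and the C8 methoxy oxygen. This directs A2 to the methyl-bearing double bond, fixes the regiochemistry and should differentiate the faces, giving the cis-fused endo adduct A3.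
- In its favour: a catalytic enantioselective step would make the quaternary C5 and the whole bicyclic frame from two small achiral partners, and A3 already carries oxygen at C3, C8 and C9.
- Against it here: the endo rule places C15 anti to C14 and gives a cis ring fusion, so both C4 and C10 of A3 would have to be inverted by enolisation, with the outcome left to thermodynamics. The C6 carbonyl has no counterpart in the target and must be removed without touching C8 and C9, C9 must be reduced to the equatorial alcohol, and C3 still needs a stereoselective reduction.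
- Comparison: the alternative is the better in convergence and in the number of steps to a decalin. It is the equal in that its absolute configuration also comes from a catalytic asymmetric step (cycloaddition there, ketone reduction in step 5 here). Mechanistically it fixes only C5 directly, whereas the sigmatropic step of the chosen plan delivers C5 and C10 together in the trans relationship, and the later redox and epimerisation corrections would probably use up the steps saved. Neither plan settles the alkylidene geometry in its key step.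

Alternative 2: Both rings are cut at once, at C9–C10 and C4–C5, which leads back to an open-chain 1,2-dicarbonyl compound, (5E,9Z)-9-{[tert-butyl(dimethyl)silyl]oxy}-5-methyl-2-oxoundeca-5,9-dienal A4 (the silyl group is a choice made for this discussion). With Cu(OTf)2 and 2,2'-isopropylidenebis[(4S)-4-tert-butyl-2-oxazoline] the aldehyde and ketone oxygens would be chelated. The activated C9 aldehyde would be attacked by C10 of the E alkene in a Prins step, and the tertiary cation at C5 would be captured by C4 of the Z silyl enol ether, giving the trans-fused hydroxy dione A5.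
- In its favour: four stereocentres (C4, C5, C9, C10), both rings and the C3 and C8 carbonyls would arise in one catalytic step from an achiral chain, and A5 has the relative configuration of the target at these centres. On step economy this alternative is clearly the better.
- Against it here: everything rests on one cationic cascade in which two alkene geometries must be translated through chair-like folding. The C5 cation can lose a proton instead of being trapped, the glyoxal-type terminus of A4 is prone to hydration and self-condensation, and enantiocontrol must reach from the chelated C9 to the distant C4–C5 bond. Afterwards the ketones at C3 and C8 of A5 must be told apart, and C3 reduced to the equatorial alcohol against the shielding by axial C14.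
- Comparison: the alternative is shorter and sets C4 directly (here C4 needs step 8), and it is the equal in leaving the alkylidene to a later stage. The chosen plan is the more conservative in mechanism: a concerted rearrangement through the only accessible boat geometry transfers one defined stereocentre into C5 and C10, and a failure of any later step does not cost the skeleton.

Alternative 3: Ring B is cut at C7–C8 and the methyl C13 is removed from C11 in the same operation, which leads to an alkynyl aldehyde on a complete ring A, compound A6. Ni(cod)2 would couple the aldehyde and the alkyne of A6 to an oxanickelacycle, Me2Zn would transfer methyl to nickel, and reductive elimination would place it on C11. A7 would thus form with C8 and C13 syn on the new alkene, the target geometry.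
- In its favour: this is the only plan discussed in which the geometry of the C7=C11 bond follows from the mechanism, and on this point the alternative is the better. Ring B, C13 and the alkene would come in one step, against four steps (12 and 14–16) here.
- Against it: the step needs a substrate, A6, that already contains all five ring stereocentres, including the quaternary C5 and an epimerisable α-silyloxy aldehyde, so the disconnection does not address the hard part of ring A. The cyclisation must close a six-membered ring next to a quaternary carbon, and the C8 carbinol must be oxidised afterwards.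
- Comparison: the two plans are complementary and not competing. The chosen key step supplies C5 and C10, this one supplies C7=C11. A merger would need a butynyl chain in place of the oxypropyl chain on C5 and a separate introduction of C8, which changes the carbon skeleton of the rearrangement substrate. In late-stage step economy the alternative is the equal or slightly the better.

Key step: step 7

Remark: positions are given in eremophilane numbering in all intermediates; compound 1 is used as the racemate because its stereocentre is lost in step 1, and zinc reagent 8 is taken as its commercial solution in THF.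

## Steps

Step 1
Reactants: 1 methyl 2-methyl-3-oxobutanoate
Product: 2 methyl (2Z)-2-methyl-3-{[(trifluoromethyl)sulfonyl]oxy}but-2-enoate
Conditions: Tf2O, LiOH (5 M aq.), toluene, 5 °C
Reagents that add atoms: trifluoromethanesulfonic anhydride, O=S(=O)(OS(=O)(=O)C(F)(F)F)C(F)(F)F
Why: O-Triflation of a β-keto ester enolate; lithium held between the two carbonyl oxygens keeps the enolate U-shaped, so the triflate should form syn to the ester (Z), which is the geometry needed for C4=C5.

Step 2
Reactants: 3 [(prop-2-en-1-yloxy)methyl]benzene; 2 methyl (2Z)-2-methyl-3-{[(trifluoromethyl)sulfonyl]oxy}but-2-enoate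
Product: 5 methyl (2Z)-6-(benzyloxy)-2,3-dimethylhex-2-enoate, via alkylborane 4 (not isolated)
Conditions: 3, 9-BBN (0.5 M in THF), 0 °C → rt; then 2, PdCl2(dppf) (5 mol%), K3PO4 (3 M aq.), DMF, 50 °C
Reagents that add atoms: none
Why: Anti-Markovnikov hydroboration gives the primary B-alkyl-9-BBN, which is coupled in a B-alkyl Suzuki–Miyaura reaction; oxidative addition of zerovalent palladium into the C–OTf bond and reductive elimination go with retention, so the chain (C6) takes the place of the triflate syn to the ester carbon (C3) and the two methyls (C14, C15) end up syn.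

Step 3
Reactants: 5 methyl (2Z)-6-(benzyloxy)-2,3-dimethylhex-2-enoate
Product: 6 (2Z)-6-(benzyloxy)-2,3-dimethylhex-2-enoic acid
Conditions: LiOH·H2O, THF–MeOH–H2O, 50 °C; then 1 M HCl to pH 3
Reagents that add atoms: lithium hydroxide, [Li+].[OH-]
Why: Saponification of a hindered conjugated ester; hydroxide does not touch the benzyl ether, and a fully substituted enoate has no low-energy path for geometric isomerisation under these conditions.

Step 4
Reactants: 6 (2Z)-6-(benzyloxy)-2,3-dimethylhex-2-enoic acid; 8 (4-ethoxy-4-oxobutyl)zinc bromide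
Product: 9 ethyl (6Z)-10-(benzyloxy)-6,7-dimethyl-5-oxodec-6-enoate, via acid chloride 7 (not isolated)
Conditions: (COCl)2, DMF (cat.), CH2Cl2, 0 °C → rt, concentrate; then 8 (0.5 M in THF), Pd(PPh3)4 (5 mol%), THF, 0 °C → rt
Reagents that add atoms: none
Why: Negishi acylation: zerovalent palladium inserts into the acyl chloride and the alkylzinc transfers the C2–C1–C10–C9 chain; the organozinc tolerates its own ester and does not add to the ketone formed, and the neutral conditions should leave the alkene geometry intact.

Step 5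
Reactants: 9 ethyl (6Z)-10-(benzyloxy)-6,7-dimethyl-5-oxodec-6-enoate
Product: 10 ethyl (5S,6Z)-10-(benzyloxy)-5-hydroxy-6,7-dimethyldec-6-enoate
Conditions: (R)-2-methyl-CBS-oxazaborolidine (20 mol%), catecholborane, toluene, −78 °C; MeOH quench
Reagents that add atoms: none
Why: Corey–Bakshi–Shibata reduction; the ketone should bind to the catalyst boron with the branched alkenyl group as the large substituent away from the catalyst framework, so that hydride from the nitrogen-bound borane gives the (S)-carbinol at C3 with the (R)-catalyst; the ester is inert to catecholborane at this temperature.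

Step 6
Reactants: 10 ethyl (5S,6Z)-10-(benzyloxy)-5-hydroxy-6,7-dimethyldec-6-enoate
Product: 12 (6S)-6-[(2Z)-6-(benzyloxy)-3-methylhex-2-en-2-yl]oxan-2-one, via hydroxy acid 11 (not isolated)
Conditions: LiOH, THF–H2O, 0 °C → rt; 1 M HCl to pH 4, extract; then EDC·HCl, DMAP (cat.), CH2Cl2, 0 °C → rt
Reagents that add atoms: none
Why: Saponification followed by carbodiimide lactonisation closes the six-membered ring by acyl transfer to the C3 hydroxyl; the C3–O bond is not broken, so the configuration is kept, and acid catalysis is avoided because this allylic C–O bond would ionise easily.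

Step 7
Reactants: 12 (6S)-6-[(2Z)-6-(benzyloxy)-3-methylhex-2-en-2-yl]oxan-2-one
Product: 15 (1R,2S)-2-[3-(benzyloxy)propyl]-2,3-dimethylcyclohex-3-ene-1-carboxylic acid, via silyl ketene acetal 13 (not isolated), via trimethylsilyl ester 14 (not isolated)
Conditions: LiN(iPr)2, Me3SiCl–Et3N, THF, −78 °C; warm to rt, exchange solvent for toluene, 105 °C; then 1 M HCl, THF, rt
Reagents that add atoms: none
Why: Deprotonation at C10 with silylation in the same flask gives the cyclic O-silyl ketene acetal 13, whose geometry is fixed by the ring; on heating it undergoes a concerted, doubly suprafacial [3,3] shift in which C5–C10 forms and C3–O breaks, giving silyl ester 14, which is hydrolysed to 15. The closest known reaction type is the Ireland–Claisen ring contraction of alkenyl lactone silyl ketene acetals to cycloalkenecarboxylic acids. Ring A (C10–C1–C2–C3–C4–C5) is closed as a pericyclic ring contraction of the oxanone: the C1–C2 tether forbids a chair, so the six reacting atoms adopt a boat within a bicyclo[2.2.2]octane-like array that has C3 and C10 as bridgeheads. C10 is controlled by the C3 carbinol centre, because C10 can reach C5 only across the face of the allyl unit from which oxygen departs. C5 is controlled by the alkene geometry: with C6 syn to C3 (Z), C14 is placed cis to the C9 carboxyl, which is the trans-decalin relationship. The step needs complete chirality transfer and an intact alkene geometry; the single accessible boat secures the first and the triflate-derived Z alkene of steps 1 and 2 the second. The price is an eclipsing contact between C6 and C1 and bond formation at a fully substituted terminus, which is why the rearrangement is run hot after trapping the enolate cold.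

Step 8
Reactants: 15 (1R,2S)-2-[3-(benzyloxy)propyl]-2,3-dimethylcyclohex-3-ene-1-carboxylic acid
Product: 16 (1R,2R,3S,4R)-3-[3-(benzyloxy)propyl]-4-(hydroxymethyl)-2,3-dimethylcyclohexan-1-ol
Conditions: BH3·THF (5 equiv), THF, 0 °C → rt; then NaOH (3 M aq.), H2O2 (30%), 0 °C → rt
Reagents that add atoms: hydrogen peroxide, OO
Why: Borane reduces the acid to the C9 carbinol and hydroborates C3=C4 with boron on the less substituted C3 and syn delivery of hydrogen to C4, and oxidation proceeds with retention. Of the two rapidly interconverting half-chairs only the one with C14 pseudoaxial has an open face (the other is shielded by the pseudoaxial C6 chain on one side and the axial C9 borate on the other), so attack anti to C14 should give the 3α-hydroxyl and 4α-hydrogen, with C15 cis to C14.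

Step 9
Reactants: 16 (1R,2R,3S,4R)-3-[3-(benzyloxy)propyl]-4-(hydroxymethyl)-2,3-dimethylcyclohexan-1-ol
Product: 17 (1R,2R,3S,4R)-4-(hydroxymethyl)-3-(3-hydroxypropyl)-2,3-dimethylcyclohexan-1-ol
Conditions: H2 (1 atm), Pd/C (10%), EtOAc, rt
Reagents that add atoms: none
Why: Hydrogenolysis of the benzyl ether; no alkene remains at this stage and no stereocentre is touched.

Step 10
Reactants: 17 (1R,2R,3S,4R)-4-(hydroxymethyl)-3-(3-hydroxypropyl)-2,3-dimethylcyclohexan-1-ol
Product: 18 (1R,2R,3R,4R)-4-hydroxy-2,3-dimethyl-2-(3-oxopropyl)cyclohexane-1-carbaldehyde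
Conditions: TEMPO (20 mol%), PhI(OAc)2 (2.3 equiv), CH2Cl2, rt
Reagents that add atoms: none
Why: Oxoammonium oxidation is selective for primary over secondary alcohols, so both primary carbinols (C8, C9) should go to aldehydes while the flanked C3 hydroxyl stays; the weakly acidic, water-poor medium should prevent over-oxidation and epimerisation at C10.

Step 11
Reactants: 18 (1R,2R,3R,4R)-4-hydroxy-2,3-dimethyl-2-(3-oxopropyl)cyclohexane-1-carbaldehyde
Product: 19 (1R,2R,3R,4R)-2,3-dimethyl-2-(3-oxopropyl)-4-[(triethylsilyl)oxy]cyclohexane-1-carbaldehyde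
Conditions: Et3SiCl, imidazole, DMF, 0 °C
Reagents that add atoms: chlorotriethylsilane, CC[Si](Cl)(CC)CC
Why: Silylation of the only hydroxyl under weakly basic conditions that should not enolise the α-branched C9 aldehyde; the triethylsilyl ether is chosen because mild acid will remove it later in the presence of the tert-butyldimethylsilyl ether.

Step 12
Reactants: 19 (1R,2R,3R,4R)-2,3-dimethyl-2-(3-oxopropyl)-4-[(triethylsilyl)oxy]cyclohexane-1-carbaldehyde
Product: 20 (1S,4aR,5R,6R,8aR)-1-hydroxy-4a,5-dimethyl-6-[(triethylsilyl)oxy]octahydronaphthalen-2(1H)-one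
Conditions: 2-(pentafluorophenyl)-6,7-dihydro-5H-pyrrolo[2,1-c][1,2,4]triazol-2-ium tetrafluoroborate (10 mol%), iPr2NEt (10 mol%), CH2Cl2 (0.02 M), rt
Reagents that add atoms: none
Why: Intramolecular crossed benzoin condensation under N-heterocyclic carbene catalysis: the carbene should add to the unhindered C8 aldehyde, and the resulting acyl-anion equivalent attacks the neopentylic C9 aldehyde in a 6-exo-trig closure, giving the C8 ketone and C9 carbinol. The C9 oxygen is expected equatorial (9S) because an axial oxygen would be 1,3-diaxial to C14, and the trans fusion is inherited from 15.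

Step 13
Reactants: 20 (1S,4aR,5R,6R,8aR)-1-hydroxy-4a,5-dimethyl-6-[(triethylsilyl)oxy]octahydronaphthalen-2(1H)-one
Product: 21 (1S,4aR,5R,6R,8aR)-1-{[tert-butyl(dimethyl)silyl]oxy}-4a,5-dimethyl-6-[(triethylsilyl)oxy]octahydronaphthalen-2(1H)-one
Conditions: tBuMe2SiOTf, 2,6-lutidine, CH2Cl2, −78 → 0 °C
Reagents that add atoms: tert-butyldimethylsilyl trifluoromethanesulfonate, CC(C)(C)[Si](C)(C)OS(=O)(=O)C(F)(F)F
Why: Silylation of the α-ketol hydroxyl with a silyl triflate and a hindered base at low temperature; it blocks the ketol shift and keeps a C9 alkoxide out of the enolate chemistry that follows.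

Step 14
Reactants: 21 (1S,4aR,5R,6R,8aR)-1-{[tert-butyl(dimethyl)silyl]oxy}-4a,5-dimethyl-6-[(triethylsilyl)oxy]octahydronaphthalen-2(1H)-one; 22 1,1-dimethoxypropan-2-one
Product: 23 (1S,4aR,5R,6R,8aR)-1-{[tert-butyl(dimethyl)silyl]oxy}-3-(2-hydroxy-1,1-dimethoxypropan-2-yl)-4a,5-dimethyl-6-[(triethylsilyl)oxy]octahydronaphthalen-2(1H)-one (mixture of diastereomers at the two new centres)
Conditions: LiN(iPr)2, THF, −78 °C; then 22, −78 °C; AcOH quench at −78 °C
Reagents that add atoms: none
Why: Kinetic deprotonation should occur at the C7 methylene and not at the C9 methine that bears the bulky silyloxy group, and the lithium enolate adds to the activated α,α-dialkoxy ketone in a directed aldol reaction; the cold quench prevents retro-aldol cleavage, and both new centres are removed in the next step.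

Step 15
Reactants: 23 (1S,4aR,5R,6R,8aR)-1-{[tert-butyl(dimethyl)silyl]oxy}-3-(2-hydroxy-1,1-dimethoxypropan-2-yl)-4a,5-dimethyl-6-[(triethylsilyl)oxy]octahydronaphthalen-2(1H)-one
Product: 25 (1S,3E,4aR,5R,6R,8aR)-1-{[tert-butyl(dimethyl)silyl]oxy}-3-(1,1-dimethoxypropan-2-ylidene)-4a,5-dimethyl-6-[(triethylsilyl)oxy]octahydronaphthalen-2(1H)-one, via mesylate 24 (not isolated)
Conditions: MeSO2Cl, Et3N, CH2Cl2, 0 °C; then DBU, rt → 40 °C
Reagents that add atoms: none
Why: Mesylation of the tertiary aldol (through the sulfene) closes the retro-aldol path, and base then eliminates by the E1cB mechanism through the C7 enolate to the conjugated tetrasubstituted alkene; the branched dimethoxymethyl group should prefer the position anti to the C8 carbonyl (E), and the geometry can still be corrected at the next stage.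

Step 16
Reactants: 25 (1S,3E,4aR,5R,6R,8aR)-1-{[tert-butyl(dimethyl)silyl]oxy}-3-(1,1-dimethoxypropan-2-ylidene)-4a,5-dimethyl-6-[(triethylsilyl)oxy]octahydronaphthalen-2(1H)-one
Product: 26 (2E)-2-[(1S,4aR,5R,6R,8aR)-1-{[tert-butyl(dimethyl)silyl]oxy}-6-hydroxy-4a,5-dimethyl-2-oxooctahydronaphthalen-3(2H)-ylidene]propanal
Conditions: AcOH–THF–H2O (3:1:1), 35 °C
Reagents that add atoms: water, O
Why: Mild aqueous acid hydrolyses the allylic dimethyl acetal and the secondary triethylsilyl ether, while the hindered tert-butyldimethylsilyl ether at C9 should survive. In the resulting 4-oxo-2-enal the E isomer, with the two carbonyl groups anti, is expected to be the more stable, and the acid allows Z to E equilibration through the dienol.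

Step 17
Reactants: 27 ethyl (2E)-4-oxobut-2-enoate; 28 2-(triphenyl-λ5-phosphanylidene)propanal
Product: 29 ethyl (2E,4E)-5-methyl-6-oxohexa-2,4-dienoate
Conditions: CH2Cl2, rt → 40 °C
Reagents that add atoms: none
Why: Wittig olefination with a stabilised ylide, which reacts only with the aldehyde and should give the E-trisubstituted enal (chain anti to the formyl group), as needed for C4=C5 of the acid.

Step 18
Reactants: 30 1-bromohexane; 31 1-phenyl-1H-tetrazole-5-thiol
Product: 32 5-(hexylsulfanyl)-1-phenyl-1H-tetrazole
Conditions: K2CO3, acetone, reflux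
Reagents that add atoms: none
Why: SN2 S-alkylation of the thiolate by a primary bromide.

Step 19
Reactants: 32 5-(hexylsulfanyl)-1-phenyl-1H-tetrazole
Product: 33 5-(hexane-1-sulfonyl)-1-phenyl-1H-tetrazole
Conditions: H2O2 (30%), (NH4)6Mo7O24·4H2O (cat.), EtOH, rt
Reagents that add atoms: hydrogen peroxide, OO
Why: Molybdate-catalysed oxidation of the sulfide to the sulfone; the tetrazole is inert.

Step 20
Reactants: 33 5-(hexane-1-sulfonyl)-1-phenyl-1H-tetrazole; 29 ethyl (2E,4E)-5-methyl-6-oxohexa-2,4-dienoate
Product: 34 ethyl (2E,4E,6E)-5-methyldodeca-2,4,6-trienoate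
Conditions: KN(SiMe3)2, DME, −60 °C; then 29, −60 °C → rt
Reagents that add atoms: none
Why: Julia–Kocienski olefination: the metallated sulfone adds to the aldehyde, and Smiles rearrangement with loss of sulfur dioxide and the tetrazolone gives the alkene; the potassium base in DME favours the anti adduct and therefore the E alkene at C6=C7, and the premetallated sulfone should attack the aldehyde faster than the dienoate.

Step 21
Reactants: 34 ethyl (2E,4E,6E)-5-methyldodeca-2,4,6-trienoate
Product: 35 (2E,4E,6E)-5-methyldodeca-2,4,6-trienoic acid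
Conditions: LiOH·H2O, THF–MeOH–H2O, rt, dark; then 1 M HCl to pH 3
Reagents that add atoms: lithium hydroxide, [Li+].[OH-]
Why: Saponification at room temperature with exclusion of light, which should leave the triene geometry unchanged.

Step 22
Reactants: 26 (2E)-2-[(1S,4aR,5R,6R,8aR)-1-{[tert-butyl(dimethyl)silyl]oxy}-6-hydroxy-4a,5-dimethyl-2-oxooctahydronaphthalen-3(2H)-ylidene]propanal; 35 (2E,4E,6E)-5-methyldodeca-2,4,6-trienoic acid
Product: 36 (1R,2R,4aR,5S,7E,8aR)-5-{[tert-butyl(dimethyl)silyl]oxy}-1,8a-dimethyl-6-oxo-7-(1-oxopropan-2-ylidene)decahydronaphthalen-2-yl (2E,4E,6E)-5-methyldodeca-2,4,6-trienoate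
Conditions: EDC·HCl, DMAP (0.2 equiv), CH2Cl2, 0 °C → rt, dark
Reagents that add atoms: none
Why: Steglich esterification of the only free hydroxyl (equatorial C3–OH); the acyl–oxygen bond is formed, so C3 keeps its configuration, and the aldehyde and the hindered ketone are inert; substoichiometric DMAP at low temperature limits isomerisation of the activated trienoate.

Step 23
Reactants: 36 (1R,2R,4aR,5S,7E,8aR)-5-{[tert-butyl(dimethyl)silyl]oxy}-1,8a-dimethyl-6-oxo-7-(1-oxopropan-2-ylidene)decahydronaphthalen-2-yl (2E,4E,6E)-5-methyldodeca-2,4,6-trienoate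
Product: 37 (1R,2R,4aR,5S,7E,8aR)-5-{[tert-butyl(dimethyl)silyl]oxy}-7-(1-hydroxypropan-2-ylidene)-1,8a-dimethyl-6-oxodecahydronaphthalen-2-yl (2E,4E,6E)-5-methyldodeca-2,4,6-trienoate
Conditions: NaBH4, EtOH–CH2Cl2, −78 °C
Reagents that add atoms: none
Why: Chemoselective 1,2-reduction of the aldehyde; at low temperature the hindered, cross-conjugated C8 ketone flanked by the silyloxy group and the trienoate ester should not react.

Step 24
Reactants: 37 (1R,2R,4aR,5S,7E,8aR)-5-{[tert-butyl(dimethyl)silyl]oxy}-7-(1-hydroxypropan-2-ylidene)-1,8a-dimethyl-6-oxodecahydronaphthalen-2-yl (2E,4E,6E)-5-methyldodeca-2,4,6-trienoate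
Product: 38 (1R,2R,4aR,5S,7E,8aR)-5-hydroxy-7-(1-hydroxypropan-2-ylidene)-1,8a-dimethyl-6-oxodecahydronaphthalen-2-yl (2E,4E,6E)-5-methyldodeca-2,4,6-trienoate
Conditions: HF·pyridine, pyridine, THF, 0 °C → rt
Reagents that add atoms: none
Why: Buffered fluoride cleavage of the C9 silyl ether; the ester, the E γ-hydroxy enone (which cannot close onto C8) and the ketol should tolerate these mildly acidic conditions.

## Compound list

1 | methyl 2-methyl-3-oxobutanoate (racemic) | COC(=O)C(C)C(C)=O | starting material
2 | methyl (2Z)-2-methyl-3-{[(trifluoromethyl)sulfonyl]oxy}but-2-enoate | COC(=O)/C(C)=C(/C)OS(=O)(=O)C(F)(F)F | intermediate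
3 | [(prop-2-en-1-yloxy)methyl]benzene | C=CCOCc1ccccc1 | starting material
4 | 9-[3-(benzyloxy)propyl]-9-borabicyclo[3.3.1]nonane | B1(CCCOCc2ccccc2)C2CCCC1CCC2 | intermediate
5 | methyl (2Z)-6-(benzyloxy)-2,3-dimethylhex-2-enoate | COC(=O)/C(C)=C(/C)CCCOCc1ccccc1 | intermediate
6 | (2Z)-6-(benzyloxy)-2,3-dimethylhex-2-enoic acid | OC(=O)/C(C)=C(/C)CCCOCc1ccccc1 | intermediate
7 | (2Z)-6-(benzyloxy)-2,3-dimethylhex-2-enoyl chloride | ClC(=O)/C(C)=C(/C)CCCOCc1ccccc1 | intermediate
8 | (4-ethoxy-4-oxobutyl)zinc bromide | CCOC(=O)CCC[Zn]Br | starting material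
9 | ethyl (6Z)-10-(benzyloxy)-6,7-dimethyl-5-oxodec-6-enoate | CCOC(=O)CCCC(=O)/C(C)=C(/C)CCCOCc1ccccc1 | intermediate
10 | ethyl (5S,6Z)-10-(benzyloxy)-5-hydroxy-6,7-dimethyldec-6-enoate | CCOC(=O)CCC[C@H](O)/C(C)=C(/C)CCCOCc1ccccc1 | intermediate
11 | (5S,6Z)-10-(benzyloxy)-5-hydroxy-6,7-dimethyldec-6-enoic acid | OC(=O)CCC[C@H](O)/C(C)=C(/C)CCCOCc1ccccc1 | intermediate
12 | (6S)-6-[(2Z)-6-(benzyloxy)-3-methylhex-2-en-2-yl]oxan-2-one | O=C1CCC[C@H](O1)/C(C)=C(/C)CCCOCc1ccccc1 | intermediate
13 | {[(2S)-2-[(2Z)-6-(benzyloxy)-3-methylhex-2-en-2-yl]-3,4-dihydro-2H-pyran-6-yl]oxy}(trimethyl)silane | C[Si](C)(C)OC1=CCC[C@H](O1)/C(C)=C(/C)CCCOCc1ccccc1 | intermediate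
14 | trimethylsilyl (1R,2S)-2-[3-(benzyloxy)propyl]-2,3-dimethylcyclohex-3-ene-1-carboxylate | C[Si](C)(C)OC(=O)[C@@H]1CCC=C(C)[C@@]1(C)CCCOCc1ccccc1 | intermediate
15 | (1R,2S)-2-[3-(benzyloxy)propyl]-2,3-dimethylcyclohex-3-ene-1-carboxylic acid | OC(=O)[C@@H]1CCC=C(C)[C@@]1(C)CCCOCc1ccccc1 | intermediate
16 | (1R,2R,3S,4R)-3-[3-(benzyloxy)propyl]-4-(hydroxymethyl)-2,3-dimethylcyclohexan-1-ol | O[C@@H]1CC[C@@H](CO)[C@](C)(CCCOCc2ccccc2)[C@H]1C | intermediate
17 | (1R,2R,3S,4R)-4-(hydroxymethyl)-3-(3-hydroxypropyl)-2,3-dimethylcyclohexan-1-ol | O[C@@H]1CC[C@@H](CO)[C@](C)(CCCO)[C@H]1C | intermediate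
18 | (1R,2R,3R,4R)-4-hydroxy-2,3-dimethyl-2-(3-oxopropyl)cyclohexane-1-carbaldehyde | O[C@@H]1CC[C@@H](C=O)[C@](C)(CCC=O)[C@H]1C | intermediate
19 | (1R,2R,3R,4R)-2,3-dimethyl-2-(3-oxopropyl)-4-[(triethylsilyl)oxy]cyclohexane-1-carbaldehyde | CC[Si](CC)(CC)O[C@@H]1CC[C@@H](C=O)[C@](C)(CCC=O)[C@H]1C | intermediate
20 | (1S,4aR,5R,6R,8aR)-1-hydroxy-4a,5-dimethyl-6-[(triethylsilyl)oxy]octahydronaphthalen-2(1H)-one | CC[Si](CC)(CC)O[C@@H]1CC[C@H]2[C@H](O)C(=O)CC[C@]2(C)[C@H]1C | intermediate
21 | (1S,4aR,5R,6R,8aR)-1-{[tert-butyl(dimethyl)silyl]oxy}-4a,5-dimethyl-6-[(triethylsilyl)oxy]octahydronaphthalen-2(1H)-one | CC[Si](CC)(CC)O[C@@H]1CC[C@H]2[C@H](O[Si](C)(C)C(C)(C)C)C(=O)CC[C@]2(C)[C@H]1C | intermediate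
22 | 1,1-dimethoxypropan-2-one | COC(OC)C(C)=O | starting material
23 | (1S,4aR,5R,6R,8aR)-1-{[tert-butyl(dimethyl)silyl]oxy}-3-(2-hydroxy-1,1-dimethoxypropan-2-yl)-4a,5-dimethyl-6-[(triethylsilyl)oxy]octahydronaphthalen-2(1H)-one (diastereomers at C3 and the carbinol carbon) | CC[Si](CC)(CC)O[C@@H]1CC[C@H]2[C@H](O[Si](C)(C)C(C)(C)C)C(=O)C(C(C)(O)C(OC)OC)C[C@]2(C)[C@H]1C | intermediate
24 | 2-[(1S,4aR,5R,6R,8aR)-1-{[tert-butyl(dimethyl)silyl]oxy}-4a,5-dimethyl-2-oxo-6-[(triethylsilyl)oxy]decahydronaphthalen-3-yl]-1,1-dimethoxypropan-2-yl methanesulfonate | CC[Si](CC)(CC)O[C@@H]1CC[C@H]2[C@H](O[Si](C)(C)C(C)(C)C)C(=O)C(C(C)(OS(C)(=O)=O)C(OC)OC)C[C@]2(C)[C@H]1C | intermediate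
25 | (1S,3E,4aR,5R,6R,8aR)-1-{[tert-butyl(dimethyl)silyl]oxy}-3-(1,1-dimethoxypropan-2-ylidene)-4a,5-dimethyl-6-[(triethylsilyl)oxy]octahydronaphthalen-2(1H)-one | CC[Si](CC)(CC)O[C@@H]1CC[C@H]2[C@H](O[Si](C)(C)C(C)(C)C)C(=O)/C(=C(\C)C(OC)OC)C[C@]2(C)[C@H]1C | intermediate
26 | (2E)-2-[(1S,4aR,5R,6R,8aR)-1-{[tert-butyl(dimethyl)silyl]oxy}-6-hydroxy-4a,5-dimethyl-2-oxooctahydronaphthalen-3(2H)-ylidene]propanal | O[C@@H]1CC[C@H]2[C@H](O[Si](C)(C)C(C)(C)C)C(=O)/C(=C(\C)C=O)C[C@]2(C)[C@H]1C | intermediate
27 | ethyl (2E)-4-oxobut-2-enoate | CCOC(=O)/C=C/C=O | starting material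
28 | 2-(triphenyl-λ5-phosphanylidene)propanal | CC(C=O)=P(c1ccccc1)(c1ccccc1)c1ccccc1 | starting material
29 | ethyl (2E,4E)-5-methyl-6-oxohexa-2,4-dienoate | CCOC(=O)/C=C/C=C(\C)C=O | intermediate
30 | 1-bromohexane | CCCCCCBr | starting material
31 | 1-phenyl-1H-tetrazole-5-thiol | Sc1nnnn1-c1ccccc1 | starting material
32 | 5-(hexylsulfanyl)-1-phenyl-1H-tetrazole | CCCCCCSc1nnnn1-c1ccccc1 | intermediate
33 | 5-(hexane-1-sulfonyl)-1-phenyl-1H-tetrazole | CCCCCCS(=O)(=O)c1nnnn1-c1ccccc1 | intermediate
34 | ethyl (2E,4E,6E)-5-methyldodeca-2,4,6-trienoate | CCCCC/C=C/C(C)=C/C=C/C(=O)OCC | intermediate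
35 | (2E,4E,6E)-5-methyldodeca-2,4,6-trienoic acid | CCCCC/C=C/C(C)=C/C=C/C(=O)O | intermediate
36 | (1R,2R,4aR,5S,7E,8aR)-5-{[tert-butyl(dimethyl)silyl]oxy}-1,8a-dimethyl-6-oxo-7-(1-oxopropan-2-ylidene)decahydronaphthalen-2-yl (2E,4E,6E)-5-methyldodeca-2,4,6-trienoate | CCCCC/C=C/C(C)=C/C=C/C(=O)O[C@@H]1CC[C@H]2[C@H](O[Si](C)(C)C(C)(C)C)C(=O)/C(=C(\C)C=O)C[C@]2(C)[C@H]1C | intermediate
37 | (1R,2R,4aR,5S,7E,8aR)-5-{[tert-butyl(dimethyl)silyl]oxy}-7-(1-hydroxypropan-2-ylidene)-1,8a-dimethyl-6-oxodecahydronaphthalen-2-yl (2E,4E,6E)-5-methyldodeca-2,4,6-trienoate | CCCCC/C=C/C(C)=C/C=C/C(=O)O[C@@H]1CC[C@H]2[C@H](O[Si](C)(C)C(C)(C)C)C(=O)/C(=C(\C)CO)C[C@]2(C)[C@H]1C | intermediate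
38 | (1R,2R,4aR,5S,7E,8aR)-5-hydroxy-7-(1-hydroxypropan-2-ylidene)-1,8a-dimethyl-6-oxodecahydronaphthalen-2-yl (2E,4E,6E)-5-methyldodeca-2,4,6-trienoate | CCCCC/C=C/C(C)=C/C=C/C(=O)O[C@@H]1CC[C@H]2[C@H](O)C(=O)/C(=C(\C)CO)C[C@]2(C)[C@H]1C | target

## Step count and least certain steps

Total step count: 24. Longest linear sequence: 19 steps (steps 1–16 and 22–24); steps 17–21 make the side-chain acid 35 in a convergent branch.

**Step 7 (key step).** The new bond is formed at a fully substituted alkene terminus with C6 eclipsing C1, so the rearrangement may be slower than decomposition of the ketene acetal (hydrolysis back to 12, C-silylation, or ionisation of the allylic C3–O bond with elimination), which would lower conversion or erode chirality transfer.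
Fallback, from 5 back to 15: reduction of 5 with iBu2AlH would give (2Z)-6-(benzyloxy)-2,3-dimethylhex-2-en-1-ol F1, and carbodiimide esterification with hex-5-enoic acid would give (2Z)-6-(benzyloxy)-2,3-dimethylhex-2-en-1-yl hex-5-enoate F2. An open-chain ester-enolate Claisen rearrangement through a chair would follow, run with a chiral bromoborane controller (the bis-sulfonamide of 1,2-diphenylethane-1,2-diamine, the enantiomer and the amine base chosen so that the enolate with C1 syn to the boron-bound oxygen is formed). It should give (2R,3S)-3-[3-(benzyloxy)propyl]-2-(but-3-en-1-yl)-3,4-dimethylpent-4-enoic acid F3, in which a less congested, unconstrained transition state sets C5 and C10. Ring-closing metathesis of F3 with the second-generation Grubbs catalyst, RuCl2(=CHPh)(H2IMes)(PCy3), would then close ring A between the isopropenyl group and the butenyl chain and return to 15.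

**Step 8.** The ring is still monocyclic and flexible, so the facial selectivity of the hydroboration may be incomplete, giving C3/C4 epimers that are hard to separate.
Fallback, from 15 back to 21: the alkene is kept until the ring fusion makes the system rigid.
- Reduction of 15 with LiAlH4 would give [(1R,2S)-2-[3-(benzyloxy)propyl]-2,3-dimethylcyclohex-3-en-1-yl]methanol F4, and cleavage of the benzyl ether with lithium in liquid ammonia would give 3-[(1S,6R)-6-(hydroxymethyl)-1,2-dimethylcyclohex-2-en-1-yl]propan-1-ol F5.
- Dess–Martin oxidation would give (1R,2S)-2,3-dimethyl-2-(3-oxopropyl)cyclohex-3-ene-1-carbaldehyde F6, and the carbene-catalysed benzoin closure of step 12 would give (1S,4aS,8aR)-1-hydroxy-4a,5-dimethyl-3,4,4a,7,8,8a-hexahydronaphthalen-2(1H)-one F7.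
- Silylation as in step 13 would give (1S,4aS,8aR)-1-{[tert-butyl(dimethyl)silyl]oxy}-4a,5-dimethyl-3,4,4a,7,8,8a-hexahydronaphthalen-2(1H)-one F8.
- Epoxidation with mCPBA anti to the axial C14 on the rigid trans-decalin would give (1S,4aS,5S,6R,8aR)-1-{[tert-butyl(dimethyl)silyl]oxy}-5,6-epoxy-4a,5-dimethyloctahydronaphthalen-2(1H)-one F9.
- Reductive opening with Cp2TiCl (from Cp2TiCl2 and Mn) and 1,4-cyclohexadiene would proceed through the tertiary C4 radical, with hydrogen delivered on the face anti to C14, and give (1S,4aR,5R,6R,8aR)-1-{[tert-butyl(dimethyl)silyl]oxy}-6-hydroxy-4a,5-dimethyloctahydronaphthalen-2(1H)-one F10.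
- Silylation of F10 with Et3SiCl returns to 21.

**Step 12.** The 1,6-dialdehyde can undergo base-induced intramolecular aldol condensation to a cyclopentene carbaldehyde, epimerise at C10 before cyclisation, react with reversed donor and acceptor roles, or undergo a ketol shift after closure.
Fallback, from 19 back to 20: reductive pinacol cyclisation of 19 with SmI2 (THF, tBuOH), in which the chelated ketyls should give the cis-diol with the C9 oxygen equatorial, would give (1S,2R,4aR,5R,6R,8aR)-4a,5-dimethyl-6-[(triethylsilyl)oxy]decahydronaphthalene-1,2-diol F11. Regioselective oxidation of its axial C8 hydroxyl through the stannylene acetal (Bu2SnO, then Br2) returns to 20.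

**Step 15 (with steps 14 and 16).** The tertiary aldol may revert before it is activated, and the tetrasubstituted alkene may form or equilibrate with insufficient preference for the E isomer, because the two substituents on C11 differ little in size.
Fallback, from 21 back to 26: the geometry is fixed through an enol triflate.
- Claisen condensation of 21 with dimethyl oxalate (LiN(SiMe3)2, THF) would give methyl (2Z)-2-[(1S,4aR,5R,6R,8aR)-1-{[tert-butyl(dimethyl)silyl]oxy}-4a,5-dimethyl-2-oxo-6-[(triethylsilyl)oxy]octahydronaphthalen-3(2H)-ylidene]-2-hydroxyacetate F12, whose enol hydroxyl is hydrogen-bonded to the C8 carbonyl.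
- Triflation (Tf2O, iPr2NEt, −78 °C) would give methyl (2Z)-2-[(1S,4aR,5R,6R,8aR)-1-{[tert-butyl(dimethyl)silyl]oxy}-4a,5-dimethyl-2-oxo-6-[(triethylsilyl)oxy]octahydronaphthalen-3(2H)-ylidene]-2-{[(trifluoromethyl)sulfonyl]oxy}acetate F13.
- Stereoretentive Negishi methylation (MeZnCl, Pd(PPh3)4) would give methyl (2E)-2-[(1S,4aR,5R,6R,8aR)-1-{[tert-butyl(dimethyl)silyl]oxy}-4a,5-dimethyl-2-oxo-6-[(triethylsilyl)oxy]octahydronaphthalen-3(2H)-ylidene]propanoate F14, with C13 syn to C8.
- Reduction of ester and ketone with iBu2AlH would give (1S,3E,4aR,5R,6R,8aR)-1-{[tert-butyl(dimethyl)silyl]oxy}-3-(1-hydroxypropan-2-ylidene)-4a,5-dimethyl-6-[(triethylsilyl)oxy]decahydronaphthalen-2-ol F15.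
- Dess–Martin oxidation of both allylic alcohols would give (2E)-2-[(1S,4aR,5R,6R,8aR)-1-{[tert-butyl(dimethyl)silyl]oxy}-4a,5-dimethyl-2-oxo-6-[(triethylsilyl)oxy]octahydronaphthalen-3(2H)-ylidene]propanal F16.
- Removal of the triethylsilyl group from F16 with AcOH–THF–H2O returns to 26.

## Further compounds

F1 | step 7 | (2Z)-6-(benzyloxy)-2,3-dimethylhex-2-en-1-ol | OC/C(C)=C(/C)CCCOCc1ccccc1
F2 | step 7 | (2Z)-6-(benzyloxy)-2,3-dimethylhex-2-en-1-yl hex-5-enoate | C=CCCCC(=O)OC/C(C)=C(/C)CCCOCc1ccccc1
F3 | step 7 | (2R,3S)-3-[3-(benzyloxy)propyl]-2-(but-3-en-1-yl)-3,4-dimethylpent-4-enoic acid | OC(=O)[C@H](CCC=C)[C@](C)(CCCOCc1ccccc1)C(C)=C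
F4 | step 8 | [(1R,2S)-2-[3-(benzyloxy)propyl]-2,3-dimethylcyclohex-3-en-1-yl]methanol | OC[C@@H]1CCC=C(C)[C@@]1(C)CCCOCc1ccccc1
F5 | step 8 | 3-[(1S,6R)-6-(hydroxymethyl)-1,2-dimethylcyclohex-2-en-1-yl]propan-1-ol | OC[C@@H]1CCC=C(C)[C@@]1(C)CCCO
F6 | step 8 | (1R,2S)-2,3-dimethyl-2-(3-oxopropyl)cyclohex-3-ene-1-carbaldehyde | O=C[C@@H]1CCC=C(C)[C@@]1(C)CCC=O
F7 | step 8 | (1S,4aS,8aR)-1-hydroxy-4a,5-dimethyl-3,4,4a,7,8,8a-hexahydronaphthalen-2(1H)-one | C1C[C@H]2[C@H](O)C(=O)CC[C@]2(C)C(C)=C1
F8 | step 8 | (1S,4aS,8aR)-1-{[tert-butyl(dimethyl)silyl]oxy}-4a,5-dimethyl-3,4,4a,7,8,8a-hexahydronaphthalen-2(1H)-one | C1C[C@H]2[C@H](O[Si](C)(C)C(C)(C)C)C(=O)CC[C@]2(C)C(C)=C1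
F9 | step 8 | (1S,4aS,5S,6R,8aR)-1-{[tert-butyl(dimethyl)silyl]oxy}-5,6-epoxy-4a,5-dimethyloctahydronaphthalen-2(1H)-one | C1C[C@H]2[C@H](O[Si](C)(C)C(C)(C)C)C(=O)CC[C@]2(C)[C@]3(C)O[C@H]13
F10 | step 8 | (1S,4aR,5R,6R,8aR)-1-{[tert-butyl(dimethyl)silyl]oxy}-6-hydroxy-4a,5-dimethyloctahydronaphthalen-2(1H)-one | O[C@@H]1CC[C@H]2[C@H](O[Si](C)(C)C(C)(C)C)C(=O)CC[C@]2(C)[C@H]1C
F11 | step 12 | (1S,2R,4aR,5R,6R,8aR)-4a,5-dimethyl-6-[(triethylsilyl)oxy]decahydronaphthalene-1,2-diol | CC[Si](CC)(CC)O[C@@H]1CC[C@H]2[C@H](O)[C@H](O)CC[C@]2(C)[C@H]1C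
F12 | step 15 | methyl (2Z)-2-[(1S,4aR,5R,6R,8aR)-1-{[tert-butyl(dimethyl)silyl]oxy}-4a,5-dimethyl-2-oxo-6-[(triethylsilyl)oxy]octahydronaphthalen-3(2H)-ylidene]-2-hydroxyacetate | CC[Si](CC)(CC)O[C@@H]1CC[C@H]2[C@H](O[Si](C)(C)C(C)(C)C)C(=O)/C(=C(\O)C(=O)OC)C[C@]2(C)[C@H]1C
F13 | step 15 | methyl (2Z)-2-[(1S,4aR,5R,6R,8aR)-1-{[tert-butyl(dimethyl)silyl]oxy}-4a,5-dimethyl-2-oxo-6-[(triethylsilyl)oxy]octahydronaphthalen-3(2H)-ylidene]-2-{[(trifluoromethyl)sulfonyl]oxy}acetate | CC[Si](CC)(CC)O[C@@H]1CC[C@H]2[C@H](O[Si](C)(C)C(C)(C)C)C(=O)/C(=C(\OS(=O)(=O)C(F)(F)F)C(=O)OC)C[C@]2(C)[C@H]1C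
F14 | step 15 | methyl (2E)-2-[(1S,4aR,5R,6R,8aR)-1-{[tert-butyl(dimethyl)silyl]oxy}-4a,5-dimethyl-2-oxo-6-[(triethylsilyl)oxy]octahydronaphthalen-3(2H)-ylidene]propanoate | CC[Si](CC)(CC)O[C@@H]1CC[C@H]2[C@H](O[Si](C)(C)C(C)(C)C)C(=O)/C(=C(\C)C(=O)OC)C[C@]2(C)[C@H]1C
F15 | step 15 | (1S,3E,4aR,5R,6R,8aR)-1-{[tert-butyl(dimethyl)silyl]oxy}-3-(1-hydroxypropan-2-ylidene)-4a,5-dimethyl-6-[(triethylsilyl)oxy]decahydronaphthalen-2-ol (both C2 epimers) | CC[Si](CC)(CC)O[C@@H]1CC[C@H]2[C@H](O[Si](C)(C)C(C)(C)C)C(O)/C(=C(\C)CO)C[C@]2(C)[C@H]1C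
F16 | step 15 | (2E)-2-[(1S,4aR,5R,6R,8aR)-1-{[tert-butyl(dimethyl)silyl]oxy}-4a,5-dimethyl-2-oxo-6-[(triethylsilyl)oxy]octahydronaphthalen-3(2H)-ylidene]propanal | CC[Si](CC)(CC)O[C@@H]1CC[C@H]2[C@H](O[Si](C)(C)C(C)(C)C)C(=O)/C(=C(\C)C=O)C[C@]2(C)[C@H]1C
A1 | alternative 1 | 2-methoxy-5-methylcyclohexa-2,5-diene-1,4-dione | COC1=CC(=O)C(C)=CC1=O
A2 | alternative 1 | triisopropyl{[(3Z)-penta-1,3-dien-3-yl]oxy}silane | C=C/C(O[Si](C(C)C)(C(C)C)C(C)C)=C/C
A3 | alternative 1 | (4aR,5S,8aS)-2-methoxy-4a,5-dimethyl-6-[(triisopropylsilyl)oxy]-4a,5,8,8a-tetrahydronaphthalene-1,4-dione | C[C@@H]1C(O[Si](C(C)C)(C(C)C)C(C)C)=CC[C@@H]2C(=O)C(OC)=CC(=O)[C@]12C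
A4 | alternative 2 | (5E,9Z)-9-{[tert-butyl(dimethyl)silyl]oxy}-5-methyl-2-oxoundeca-5,9-dienal | O=CC(=O)CC/C(C)=C/CC/C(O[Si](C)(C)C(C)(C)C)=C/C
A5 | alternative 2 | (1S,4aS,5R,8aR)-1-hydroxy-4a,5-dimethyloctahydronaphthalene-2,6(1H,3H)-dione | O=C1CC[C@H]2[C@H](O)C(=O)CC[C@]2(C)[C@H]1C
A6 | alternative 3 | (2S)-2-{[tert-butyl(dimethyl)silyl]oxy}-2-[(1R,2R,3R,4R)-2-(4-{[tert-butyl(dimethyl)silyl]oxy}but-2-yn-1-yl)-4-[(4-methoxybenzyl)oxy]-2,3-dimethylcyclohexyl]acetaldehyde | COc1ccc(CO[C@@H]2CC[C@@H]([C@H](O[Si](C)(C)C(C)(C)C)C=O)[C@](C)(CC#CCO[Si](C)(C)C(C)(C)C)[C@H]2C)cc1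
A7 | alternative 3 | (1S,2S,3E,4aR,5R,6R,8aR)-1-{[tert-butyl(dimethyl)silyl]oxy}-3-(1-{[tert-butyl(dimethyl)silyl]oxy}propan-2-ylidene)-6-[(4-methoxybenzyl)oxy]-4a,5-dimethyldecahydronaphthalen-2-ol | COc1ccc(CO[C@@H]2CC[C@H]3[C@H](O[Si](C)(C)C(C)(C)C)[C@@H](O)/C(=C(\C)CO[Si](C)(C)C(C)(C)C)C[C@]3(C)[C@H]2C)cc1
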